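Compound numbers are those of the steps and of the compound list. Ring positions follow flavone numbering (O1, C2 to C8a, C1' to C6'). The open chain of 11 is numbered from the ester carbon C1 to the aroyl carbon C9, so that chain C1 to C6 become C8a, C8, C7, C6, C5, C4a and chain C7, C8, C9 become C4, C3, C2.

Assumption: 8 and 11 are handled as mixtures of enol tautomers and of stereoisomers at their methoxy-bearing carbons, which epimerize freely and become aromatic carbons in step 6; 5 is taken to be purchasable.

## Analysis of the target

16 is a flavone: benzene ring A is fused to the 4-pyranone ring C, and C2 of ring C carries the phenyl ring B. It has no stereocentre, so the synthesis is entirely a problem of regiochemistry. Ring A is hexasubstituted, with hydroxyl groups at C5 and C6, methoxy groups at C7 and C8, the ring oxygen O1 on C8a and the carbonyl carbon C4 on C4a; ring B carries a hydroxyl at C2' and a methoxy group at C6', both ortho to the hindered C2–C1' bond. The C5/C6 diol is an electron-rich catechol that air oxidizes to an ortho-quinone in base, and the pyranone opens at C2 under strong base, so the free diol should appear last and the late steps should be mild. The difficulty is that six oxygen atoms of three kinds (hydroxyl, methyl ether, ring oxygen) must sit on defined carbons, that ring A has no free position for aromatic substitution, and that no simple benzene with this pattern can be bought. The feature used here is that the oxygens on C5, C7 and C8a stand in a 1,3,5-relationship, as in a phloroglucinol formed by folding a chain of alternating carbonyl and sp3 carbons, and that the oxygens on C6 and C8 can ride into the ring as methoxy groups on the two carbons in between. Such a ring is symmetric about the C4a–C7 axis (5,7-diol, 6,8-dimethyl ether), so the target pattern then needs one methylation at O7 and one demethylation at O6, both steered by the 5-hydroxyl that is hydrogen-bonded to the C4 carbonyl.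

## Retrosynthetic reasoning

**Ether adjustments, 16 back to 13.** The last bonds to be dealt with lie outside the skeleton. Going backwards, a methyl group is placed on O6 (15), a benzyl group on O2' (14), and the methyl group on O7 is taken off (13). This leads to 13 because it has the symmetric ring A that a folded chain delivers. Forwards, O7 must be methylated beside the chelated 5-hydroxyl, and afterwards only the methyl ether flanking that hydroxyl may be cleaved. The benzyl group keeps O2' out of the ring closure and out of the methylation, and it is removed before the diol is set free.

**Ring C, 13 back to 12.** The O1–C2 bond is cut, which turns the pyranone into an ortho-hydroxyaryl 1,3-diketone. The cut belongs here because the two hydroxyls ortho to the acyl group of 12 are equivalent, so closure can give only one flavone, and because ring B has no free hydroxyl and cannot take the part of ring A. The forward reaction is an acid-catalysed cyclodehydration.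

**Ring A, 12 back to 11.** The C4a–C8a bond is cut. This opens the benzene ring to a chain of an ester carbon (later C8a), two methoxy-bearing methines (C8 and C6) separated by a ketone (C7), and the ketones that become C5, C4 and C2. No other cut of ring A gives a precursor in which every ring carbon is at the right oxidation level and every oxygen is in place. The gain is that ring A and its five oxygens come from acyclic esters. The forward reaction must make the methylene carbon between the C5 and C4 carbonyls attack the ester carbon (Claisen mode) faster than any carbanion attacks a ketone (aldol modes).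

**Chain assembly, 11 back to 8 and 4.** The chain is cut between chain carbons C6 and C7, the later C4a–C4 bond. This gives the diketo ester 8, which holds both methoxy groups and reacts through its terminal methyl group, and the aroylacetate 4, which acts as acyl donor. The cut is not placed one bond nearer the ester end, where the donor would be a symmetrical β-keto diester. Such a donor keeps an acidic methine proton even as its mono-salt and would quench any carbanion basic enough to attack an ester. Here the donor is used as its enolate 10, which has no acidic proton left, and the nucleophile as its trianion 9, whose terminal carbon is the most reactive site.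

**Methoxy groups, 8 back to 7 and 5.** The two C–O bonds at C2 and C4 are cut. These carbons are the two doubly activated methylene groups of 5, the only positions that accept a diazo group under amine base. Diazo transfer followed by carbenoid O–H insertion therefore puts oxygen exactly where ring A needs it and leaves the terminal methyl group free for the chain extension.

**Aryl part, 4 back to 2, 3 and 1.** The bond between the methylene carbon and the ester carbon of 4 is cut. 3 supplies the carbon that ends as C4 of the flavone, and the methyl ketone 2 is the benzyl ether of the bought phenol 1. Ring B with both its oxygens and the carbons C2 and C3 enter in one piece, so the hindered C2–C1' bond never has to be made.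

## Alternatives that were turned down

**Alternative 1:** The bond cut is C2–C1', between ring C and ring B, with the 2'-oxygen used as a temporary ester tether to a carboxyl group on C3.
- Forward key step: a zerovalent palladium catalyst would insert into the carbon–iodine bond of the aryl ester A2 and deliver the aryl group to the unsubstituted C2 of the chromone, closing a six-membered lactone to give A1. Lactone opening and loss of the C3 carboxyl group would then leave the flavone with its 2'-hydroxyl free.
- For it: the hindered C2–C1' bond is made intramolecularly, ring B needs no protecting group, and the plan is convergent.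
- Against it: ring A must be brought in as a ready-made pentaoxygenated benzene, so the oxygen pattern of ring A is moved into the starting material and not solved. The carbon to be arylated is the electron-poor β-carbon of a vinylogous ester, and after carbopalladation there is no syn β-hydrogen, so turnover depends on a base-assisted pathway. The aryl ester is an activated ester next to a ring that opens under base, and oxidative addition must occur at a di-ortho-substituted iodide.
- Comparison: after A1, the lactone opening, the decarboxylation and demethylations at C5 and C6 are still to come, so the step count is no lower. On precedent of the bond-forming event it is the stronger plan, because palladium-mediated aryl–aryl closure through an ester tether is a well-studied reaction class and the chain folding chosen here is not. The chosen route offers in return a ring A built with all its oxygens from acyclic esters.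

**Alternative 2:** The bonds cut are C8–C8a and C4a–C5; ring A is built onto a finished 2-aryl-4-pyranone from the four carbons of a squaric ester.
- Forward key step: a metalated pyranone would add to the squaric ester to give the cyclobutenone A4. On heating, A4 opens to a vinylketene whose ketene carbon bonds to the neighbouring C–H carbon of the pyranone in a six-electron electrocyclization, and tautomerization gives the hydroquinone A3.
- For it: the key step needs no reagent, its regiochemistry is fixed by connectivity, and the ring expansion of 4-aryl-4-hydroxycyclobutenones is better precedented than the key step chosen here.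
- Against it: A3 has the 5,8-diol and 6,7-dimethyl ether pattern, so O8 must be methylated and the methyl ether at O6 cleaved afterwards. Methylation of A3 at O8 would lead to 14, and from there the end game is the same as in the chosen route, so nothing is saved in selectivity. The pyranone must be metalated at C3 next to an unsubstituted C2, a position where nucleophiles attack and open 4-pyranones, and the halogenated aryl pyranone needed is itself several steps away.
- Comparison: the chosen route reaches 14 in eight steps from bought materials without any organometallic pyranone; what it gives up is the certainty of the pericyclic closure.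

**Alternative 3:** The bond cut is O1–C2; ring C is closed from a fully substituted 1,4-benzoquinone that carries a 1-methoxy-3-arylallyl side chain on the later C4a.
- Forward key step: a tertiary amine would move the proton of side-chain carbon C4 of the quinone A6 onto the remote quinone oxygen. The resulting ortho-quinone methide closes by an oxa-six-electron electrocyclization to the 2H-chromen-6-ol A5.
- For it: the oxygen on C6 emerges as the only free hydroxyl of ring A, set apart by the mechanism, so the later demethylation concerns only the methyl ether at O5, the easiest to cleave. On the differentiation of O6 this plan is stronger than the chosen one, which relies on a selective demethylation.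
- Against it: A5 is a 4-methoxy-2H-chromene, the enol ether of a flavanone, so hydrolysis and a dehydrogenation are needed to reach the flavone, and the dehydrogenation must be done on an electron-rich para-oxygenated phenol that oxidants turn back into a quinone. A6 needs a pentaoxygenated benzene with a carbon side chain, which is the ring A problem in another form. The base-induced tautomerization competes with conjugate addition of the amine to the quinone and with isomerization of the side chain.
- Comparison: it would be clearly longer. The chosen route makes ring A and its five oxygens in one step and stays at the flavone oxidation level from the closure of ring C on. It pays for this with two selective ether operations whose direction is set by the chelated 5-hydroxyl.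

Key step: step 6

## Route

Step 1
Reactants: 1 1-(2-hydroxy-6-methoxyphenyl)ethanone
Product: 2 1-(2-benzyloxy-6-methoxyphenyl)ethanone
Conditions: BnBr (1.2 equiv), K2CO3 (2 equiv), DMF, 60 °C
Reagents that add atoms: benzyl bromide, BrCc1ccccc1
Why: Williamson ether synthesis; the phenoxide of 1, hydrogen-bonded to the acetyl group and therefore alkylated in a polar solvent with warming, attacks the benzylic bromide. The benzyl ether should withstand the polyanion, alkoxide, acid and methylation stages and leaves by hydrogenolysis.

Step 2
Reactants: 2 1-(2-benzyloxy-6-methoxyphenyl)ethanone; 3 dimethyl carbonate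
Product: 4 methyl 3-(2-benzyloxy-6-methoxyphenyl)-3-oxopropanoate
Conditions: NaH (2.5 equiv), 3 (4 equiv), THF, reflux; then cold 1 M HCl
Reagents that add atoms: none
Why: Crossed Claisen condensation of the methyl ketone enolate with a non-enolizable carbonate, driven forward by deprotonation of the β-keto ester formed. The two ortho substituents shield the aryl carbonyl but not the reacting methyl group.

Step 3
Reactants: 5 methyl 3,5-dioxohexanoate
Product: 7 methyl 2,4-bis(diazo)-3,5-dioxohexanoate, via methyl 4-diazo-3,5-dioxohexanoate 6 (not isolated)
Conditions: 4-acetamidobenzenesulfonyl azide (2.3 equiv), Et3N (3 equiv), MeCN, 0 °C to rt; 7 kept in solution behind a shield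
Reagents that add atoms: 4-acetamidobenzenesulfonyl azide, CC(=O)Nc1ccc(cc1)S(=O)(=O)N=[N+]=[N-]
Why: Regitz diazo transfer to both doubly activated methylene groups; C4, between two ketones, should react first to give 6, and C2, between ketone and ester, second. The singly activated C6 methyl group is not acidic enough to react under amine base.

Step 4
Reactants: 7 methyl 2,4-bis(diazo)-3,5-dioxohexanoate
Product: 8 methyl 2,4-dimethoxy-3,5-dioxohexanoate
Conditions: Rh2(OAc)4 (2 mol %), MeOH (10 equiv), CH2Cl2, 40 °C, slow addition of 7
Reagents that add atoms: methanol, CO
Why: Dirhodium-carbenoid O–H insertion; each diazo carbon loses N2 to give an electrophilic carbenoid that methanol captures through an oxonium ylide and a proton shift, and excess methanol with slow addition should suppress carbenoid–diazo coupling. The stereocentres formed at C2 and C4 are not controlled and need not be, because both carbons become aromatic in step 6.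

Step 5
Reactants: 8 methyl 2,4-dimethoxy-3,5-dioxohexanoate; 4 methyl 3-(2-benzyloxy-6-methoxyphenyl)-3-oxopropanoate
Product: 11 methyl 9-(2-benzyloxy-6-methoxyphenyl)-2,4-dimethoxy-3,5,7,9-tetraoxononanoate, via trilithium salt of the diketo ester trianion 9 (not isolated), via lithium enolate of the aroylacetate 10 (not isolated)
Conditions: 8 (1.3 equiv), LiN(iPr)2 (3.3 equiv per 8), THF, −78 to 0 °C; 4, LiN(SiMe3)2 (1.05 equiv), THF, 0 °C; enolate solution added to the trianion, 0 °C to rt; cold 1 M HCl; crude 11 used at once
Reagents that add atoms: none
Why: Crossed Claisen condensation in the form of the acylation of a polyanion by the salt of a β-keto ester; the terminal C6 carbanion of 9, the last formed and most basic site, should add to the ester carbonyl of 10, which has no acidic proton left to quench it, and loss of methoxide gives the polyenolate of 11. The internal carbons C2 and C4 of 9 are tertiary, delocalized enolate carbons and should not compete.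

Step 6
Reactants: 11 methyl 9-(2-benzyloxy-6-methoxyphenyl)-2,4-dimethoxy-3,5,7,9-tetraoxononanoate
Product: 12 1-(2-benzyloxy-6-methoxyphenyl)-3-(2,4,6-trihydroxy-3,5-dimethoxyphenyl)propane-1,3-dione
Conditions: Mg(OMe)2 (8 equiv), MeOH, 25 °C then 50 °C, argon; then cold 1 M HCl
Reagents that add atoms: none
Why: Proposed new method: Mg(OMe)2 should turn 11 into a chelated magnesium polyenolate in which the carbons flanked by two ketones (C4, C6, C8) are ionized and the C3, C5, C7 and C9 carbonyls are tied up as diketonates, so that the ester carbon C1, whose neighbour C2 is the least acidic position, remains the most electrophilic carbonyl of the chain. The C6 carbanion adds to C1, the tetrahedral intermediate expels methoxide, and the resulting 2-acylcyclohexane-1,3,5-trione enolizes at once to the aromatic triol 12, which makes the closure irreversible. The closest known reaction is the base-mediated (Mg(OMe)2 or KOH) Claisen cyclization of 3,5,7-triketo esters to acylphloroglucinols; what has not been shown is this closure on a chain that carries alkoxy groups on both carbons between the reacting ester and the nucleophilic site and a further β-diketone beyond it. Ring A closes in a 6-exo-trig, Dieckmann-type mode, forming the C4a–C8a bond (chain C6–C1). No stereocentre is formed, and the two epimerizable centres at C2 and C4 become aromatic carbons. The step needs Claisen closure to win over the aldol closures C8 to C3, C2 to C7 and C4 to C9 and over O-lactonization to a 2-pyranone. C2 and C4 are methines, so an aldol adduct through them would be quaternary, could not aromatize by loss of water and should revert; the C9 carbonyl is twisted and shielded by the two ortho substituents of ring B; C3 is deactivated as part of the C3–C4–C5 diketonate; and a pyranone formed by O-attack is reopened by methoxide to the same chain.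

Step 7
Reactants: 12 1-(2-benzyloxy-6-methoxyphenyl)-3-(2,4,6-trihydroxy-3,5-dimethoxyphenyl)propane-1,3-dione
Product: 13 2-(2-benzyloxy-6-methoxyphenyl)-5,7-dihydroxy-6,8-dimethoxy-4H-chromen-4-one
Conditions: H2SO4 (cat.), AcOH, 60 °C
Reagents that add atoms: none
Why: Acid-catalysed cyclodehydration of an ortho-hydroxyaryl 1,3-diketone, the closing stage of the Baker–Venkataraman flavone synthesis; a ring A hydroxyl next to the acyl group adds to the C2 carbonyl in a 6-exo-trig closure and water is lost. The two ortho hydroxyls of 12 are equivalent by the symmetry of ring A and ring B has no free hydroxyl, so only one flavone can form.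

Step 8
Reactants: 13 2-(2-benzyloxy-6-methoxyphenyl)-5,7-dihydroxy-6,8-dimethoxy-4H-chromen-4-one
Product: 14 2-(2-benzyloxy-6-methoxyphenyl)-5-hydroxy-6,7,8-trimethoxy-4H-chromen-4-one
Conditions: MeI (1.1 equiv), K2CO3 (1.1 equiv), acetone, reflux
Reagents that add atoms: iodomethane, CI
Why: Williamson etherification under weak base; the 7-hydroxyl, para to the C4 carbonyl, is the more acidic and is free, whereas the 5-hydroxyl is held in a hydrogen bond to the C4 carbonyl and should stay untouched with one equivalent of reagent. The benzyl ether keeps O2' out of the reaction.

Step 9
Reactants: 14 2-(2-benzyloxy-6-methoxyphenyl)-5-hydroxy-6,7,8-trimethoxy-4H-chromen-4-one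
Product: 15 5-hydroxy-2-(2-hydroxy-6-methoxyphenyl)-6,7,8-trimethoxy-4H-chromen-4-one
Conditions: H2 (1 atm), Pd/C (10% palladium on carbon), EtOAc–MeOH, rt
Reagents that add atoms: none
Why: Hydrogenolysis of the benzyl aryl ether on palladium; the C2=C3 bond belongs to the pyranone and should not be reduced at one atmosphere and room temperature. Removing the benzyl group here leaves the oxidation-prone diol to be formed only in the last step.

Step 10
Reactants: 15 5-hydroxy-2-(2-hydroxy-6-methoxyphenyl)-6,7,8-trimethoxy-4H-chromen-4-one
Product: 16 5,6-dihydroxy-2-(2-hydroxy-6-methoxyphenyl)-7,8-dimethoxy-4H-chromen-4-one (5,6,2'-trihydroxy-7,8,6'-trimethoxyflavone)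
Conditions: AlBr3 (anhydrous, 6 equiv), MeCN, 0 °C to rt, argon; then 2 M HCl, 50 °C
Reagents that add atoms: none
Why: Chelation-directed Lewis-acid cleavage of an aryl methyl ether; AlBr3 binds between O5 and the C4 carbonyl oxygen, the aluminium phenoxide activates the neighbouring 6-methoxy oxygen, and bromide removes its methyl group by SN2 to leave a stable 5,6-catecholate chelate. The ethers at C7, C8 and C6' have no such neighbour and the nitrile solvent tempers the Lewis acid; acidic work-up should release 16.

## Compound list

1 | 1-(2-hydroxy-6-methoxyphenyl)ethanone (2-hydroxy-6-methoxyacetophenone) | COc1cccc(O)c1C(C)=O | starting material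
2 | 1-(2-benzyloxy-6-methoxyphenyl)ethanone | COc1cccc(OCc2ccccc2)c1C(C)=O | intermediate
3 | dimethyl carbonate | COC(=O)OC | starting material
4 | methyl 3-(2-benzyloxy-6-methoxyphenyl)-3-oxopropanoate | COC(=O)CC(=O)c1c(OC)cccc1OCc1ccccc1 | intermediate
5 | methyl 3,5-dioxohexanoate | COC(=O)CC(=O)CC(C)=O | starting material
6 | methyl 4-diazo-3,5-dioxohexanoate (formed in the flask) | COC(=O)CC(=O)C(=[N+]=[N-])C(C)=O | intermediate
7 | methyl 2,4-bis(diazo)-3,5-dioxohexanoate | COC(=O)C(=[N+]=[N-])C(=O)C(=[N+]=[N-])C(C)=O | intermediate
8 | methyl 2,4-dimethoxy-3,5-dioxohexanoate (mixture of stereoisomers and enol forms) | COC(=O)C(OC)C(=O)C(OC)C(C)=O | intermediate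
9 | trilithium salt of the 2,4,6-trianion of methyl 2,4-dimethoxy-3,5-dioxohexanoate (formed in the flask) | [Li+].[Li+].[Li+].COC(=O)C(OC)=C([O-])C(OC)=C([O-])[CH2-] | intermediate
10 | lithium (Z)-enolate of methyl 3-(2-benzyloxy-6-methoxyphenyl)-3-oxopropanoate (formed in the flask) | [Li+].COC(=O)/C=C(\[O-])c1c(OC)cccc1OCc1ccccc1 | intermediate
11 | methyl 9-(2-benzyloxy-6-methoxyphenyl)-2,4-dimethoxy-3,5,7,9-tetraoxononanoate (mixture of stereoisomers and enol forms) | COC(=O)C(OC)C(=O)C(OC)C(=O)CC(=O)CC(=O)c1c(OC)cccc1OCc1ccccc1 | intermediate
12 | 1-(2-benzyloxy-6-methoxyphenyl)-3-(2,4,6-trihydroxy-3,5-dimethoxyphenyl)propane-1,3-dione | COc1c(O)c(OC)c(O)c(C(=O)CC(=O)c2c(OC)cccc2OCc2ccccc2)c1O | intermediate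
13 | 2-(2-benzyloxy-6-methoxyphenyl)-5,7-dihydroxy-6,8-dimethoxy-4H-chromen-4-one | COc1cccc(OCc2ccccc2)c1-c1cc(=O)c2c(O)c(OC)c(O)c(OC)c2o1 | intermediate
14 | 2-(2-benzyloxy-6-methoxyphenyl)-5-hydroxy-6,7,8-trimethoxy-4H-chromen-4-one | COc1cccc(OCc2ccccc2)c1-c1cc(=O)c2c(O)c(OC)c(OC)c(OC)c2o1 | intermediate
15 | 5-hydroxy-2-(2-hydroxy-6-methoxyphenyl)-6,7,8-trimethoxy-4H-chromen-4-one | COc1cccc(O)c1-c1cc(=O)c2c(O)c(OC)c(OC)c(OC)c2o1 | intermediate
16 | 5,6-dihydroxy-2-(2-hydroxy-6-methoxyphenyl)-7,8-dimethoxy-4H-chromen-4-one (5,6,2'-trihydroxy-7,8,6'-trimethoxyflavone) | COc1cccc(O)c1-c1cc(=O)c2c(O)c(O)c(OC)c(OC)c2o1 | target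

## Step count and least certain steps

Total step count: 10. Longest linear sequence: 8 steps (steps 1, 2, 5, 6, 7, 8, 9, 10 from 1; equally steps 3 to 10 from 5).

**Step 6 (key step).**
- Risk: folding in the aldol mode, above all attack of C8 on the C3 carbonyl, which is activated by two neighbouring methoxy-bearing carbons. Retro-Claisen cleavage of the chain by methoxide at that same carbonyl is the second danger. Both arise because the chain offers four ketone carbonyls beside the one ester.
- Fallback: ring A is taken from a bought, fully methylated ketone and the diketone is made by the Baker–Venkataraman sequence, all known chemistry. It sets out from 2: iodine in pyridine (King reaction) gives 1-[2-(2-benzyloxy-6-methoxyphenyl)-2-oxoethyl]pyridinium iodide F1, which aqueous NaOH cleaves to 2-benzyloxy-6-methoxybenzoic acid F2. Steglich esterification (DCC, DMAP) of F2 with purchased 1-(6-hydroxy-2,3,4,5-tetramethoxyphenyl)ethanone F3 gives 2-acetyl-3,4,5,6-tetramethoxyphenyl 2-benzyloxy-6-methoxybenzoate F4. KOH in pyridine moves the aroyl group from oxygen to the acetyl carbon and gives 1-(2-benzyloxy-6-methoxyphenyl)-3-(2-hydroxy-3,4,5,6-tetramethoxyphenyl)propane-1,3-dione F5, and H2SO4 in AcOH closes ring C to 2-(2-benzyloxy-6-methoxyphenyl)-5,6,7,8-tetramethoxy-4H-chromen-4-one F6. AlCl3 in MeCN then removes only the methyl group on O5, next to the carbonyl group, and the route is rejoined at 14.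

**Step 5.**
- Risk: slow acylation, because the ester of 10 is deactivated by its own enolate. This leaves time for self-condensation of 9 through its ester group and for unselective ring closure of the product polyanion before the acidic work-up.
- Fallback: the ester end is masked as a lactone. It sets out from 8, which DBU in hot toluene cyclizes to 4-hydroxy-3,5-dimethoxy-6-methyl-2H-pyran-2-one F7. Two equivalents of LiN(iPr)2 give the dilithium salt of the pyranone dianion F8, a smaller carbanion without an open-chain ester, which is acylated at its 6-methyl carbon by 10 to give 6-[4-(2-benzyloxy-6-methoxyphenyl)-2,4-dioxobutyl]-4-hydroxy-3,5-dimethoxy-2H-pyran-2-one F9. Under the conditions of step 6, methoxide opens the lactone of F9, and the route is rejoined at 11, which forms in the flask and folds on to 12.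

**Step 4.**
- Risk: reaction of a carbenoid with the diazo group or carbonyl group next to it (coupling, ylide formation, Wolff rearrangement) before methanol captures it, because the two diazo carbons are separated by a single carbonyl. 7 is also an energetic compound.
- Fallback: the two methoxy groups are introduced one after the other, so that a carbenoid never has a diazo group as neighbour. It sets out from 5: one equivalent of the sulfonyl azide gives 6, which is isolated this time, and Rh2(OAc)4 in MeOH converts it to methyl 4-methoxy-3,5-dioxohexanoate F10. A second diazo transfer, now possible only at C2, gives methyl 2-diazo-4-methoxy-3,5-dioxohexanoate F11, and a second O–H insertion rejoins the route at 8.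

**Step 10.**
- Risk: demethylation beyond O6. Once the aluminium catecholate has formed, the 7-methoxy group has an aluminium phenoxide as neighbour too, and the ether at C6' may also be attacked. The product is in addition open to air oxidation during work-up.
- Fallback: the methyl group on O6 is removed by oxidation and not by a Lewis acid. It sets out from 14, in which the 5-hydroxyl is the only free phenol. IBX (2-iodoxybenzoic acid) in DMF oxidizes this ortho-methoxyphenol at the methoxy-bearing carbon C6, with loss of methanol, to the ortho-quinone 2-(2-benzyloxy-6-methoxyphenyl)-7,8-dimethoxy-4H-chromene-4,5,6-trione F12. Na2S2O4 reduces it in the same flask to 2-(2-benzyloxy-6-methoxyphenyl)-5,6-dihydroxy-7,8-dimethoxy-4H-chromen-4-one F13, and hydrogenolysis of the benzyl ether as in step 9 gives 16.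

## Further compounds

F1 | step 6 | 1-[2-(2-benzyloxy-6-methoxyphenyl)-2-oxoethyl]pyridinium iodide | COc1cccc(OCc2ccccc2)c1C(=O)C[n+]1ccccc1.[I-]
F2 | step 6 | 2-benzyloxy-6-methoxybenzoic acid | COc1cccc(OCc2ccccc2)c1C(=O)O
F3 | step 6 | 1-(6-hydroxy-2,3,4,5-tetramethoxyphenyl)ethanone (purchased) | CC(=O)c1c(O)c(OC)c(OC)c(OC)c1OC
F4 | step 6 | 2-acetyl-3,4,5,6-tetramethoxyphenyl 2-benzyloxy-6-methoxybenzoate | CC(=O)c1c(OC(=O)c2c(OC)cccc2OCc2ccccc2)c(OC)c(OC)c(OC)c1OC
F5 | step 6 | 1-(2-benzyloxy-6-methoxyphenyl)-3-(2-hydroxy-3,4,5,6-tetramethoxyphenyl)propane-1,3-dione | COc1cccc(OCc2ccccc2)c1C(=O)CC(=O)c1c(O)c(OC)c(OC)c(OC)c1OC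
F6 | step 6 | 2-(2-benzyloxy-6-methoxyphenyl)-5,6,7,8-tetramethoxy-4H-chromen-4-one | COc1cccc(OCc2ccccc2)c1-c1cc(=O)c2c(OC)c(OC)c(OC)c(OC)c2o1
F7 | step 5 | 4-hydroxy-3,5-dimethoxy-6-methyl-2H-pyran-2-one | COc1c(O)c(OC)c(C)oc1=O
F8 | step 5 | dilithium salt of the dianion of 4-hydroxy-3,5-dimethoxy-6-methyl-2H-pyran-2-one | [Li+].[Li+].[CH2-]c1oc(=O)c(OC)c([O-])c1OC
F9 | step 5 | 6-[4-(2-benzyloxy-6-methoxyphenyl)-2,4-dioxobutyl]-4-hydroxy-3,5-dimethoxy-2H-pyran-2-one | COc1c(O)c(OC)c(CC(=O)CC(=O)c2c(OC)cccc2OCc2ccccc2)oc1=O
F10 | step 4 | methyl 4-methoxy-3,5-dioxohexanoate | COC(=O)CC(=O)C(OC)C(C)=O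
F11 | step 4 | methyl 2-diazo-4-methoxy-3,5-dioxohexanoate | COC(=O)C(=[N+]=[N-])C(=O)C(OC)C(C)=O
F12 | step 10 | 2-(2-benzyloxy-6-methoxyphenyl)-7,8-dimethoxy-4H-chromene-4,5,6-trione | COc1cccc(OCc2ccccc2)c1C1=CC(=O)C2=C(O1)C(OC)=C(OC)C(=O)C2=O
F13 | step 10 | 2-(2-benzyloxy-6-methoxyphenyl)-5,6-dihydroxy-7,8-dimethoxy-4H-chromen-4-one | COc1cccc(OCc2ccccc2)c1-c1cc(=O)c2c(O)c(O)c(OC)c(OC)c2o1
A1 | alternative 1 | 1,8,9,10,11-pentamethoxy-6H,7H-chromeno[4,3-b]chromene-6,7-dione (lactone-bridged flavone) | COc1cccc2OC(=O)c3c(-c12)oc1c(OC)c(OC)c(OC)c(OC)c1c3=O
A2 | alternative 1 | 2-iodo-3-methoxyphenyl 5,6,7,8-tetramethoxy-4-oxo-4H-chromene-3-carboxylate | COc1cccc(OC(=O)c2coc3c(OC)c(OC)c(OC)c(OC)c3c2=O)c1I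
A3 | alternative 2 | 2-(2-benzyloxy-6-methoxyphenyl)-5,8-dihydroxy-6,7-dimethoxy-4H-chromen-4-one | COc1cccc(OCc2ccccc2)c1-c1cc(=O)c2c(O)c(OC)c(OC)c(O)c2o1
A4 | alternative 2 | 4-[6-(2-benzyloxy-6-methoxyphenyl)-4-oxo-4H-pyran-3-yl]-4-hydroxy-2,3-dimethoxycyclobut-2-en-1-one | COC1=C(OC)C(O)(c2coc(-c3c(OC)cccc3OCc3ccccc3)cc2=O)C1=O
A5 | alternative 3 | 2-(2-benzyloxy-6-methoxyphenyl)-4,5,7,8-tetramethoxy-2H-chromen-6-ol | COC1=CC(c2c(OC)cccc2OCc2ccccc2)Oc2c(OC)c(OC)c(O)c(OC)c12
A6 | alternative 3 | 2-[(E)-3-(2-benzyloxy-6-methoxyphenyl)-1-methoxyprop-2-en-1-yl]-3,5,6-trimethoxy-1,4-benzoquinone | COC(/C=C/c1c(OC)cccc1OCc1ccccc1)C1=C(OC)C(=O)C(OC)=C(OC)C1=O
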